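The synthesis rests on cutting the C4=C5 bond of a late tricyclic enone: C4 is the α-carbon of the enone-half cyclopentanone (ring A) and C5 the one-carbon bridge of its bicyclo[3.2.1]octane (rings B/C). One base-mediated aldol condensation closes ring A on a precursor that already carries the complete, ketal-protected saturated half: a bicyclo[3.2.1]octan-8-one whose bridgehead C10 bears a CH2–CO–CH2–CH2 chain ending at C2′ of the second tricycle. The step exploits the strained, non-enolisable C5 bridge ketone, the only carbonyl a C4 enolate can reach. Both halves derive from one allyl bicyclooctanone; dissolving-metal reduction and α-methylenation complete the target.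

Key step: step 20

Numbering (each C15 half, methyl carbons not counted): C1 exocyclic CH2 carbon (or its future position), C2, C3 (C=O), C4, C5 (one-carbon bridge), C6 (bridgehead CH), C7, C8, C9 (CH–CH3), C10 (quaternary bridgehead), C11 (CH2), C12 (CMe2). Ring A = C2–C3–C4–C5–C10, ring B = C5–C6–C7–C8–C9–C10, ring C = C5–C6–C12–C11–C10. Primes mark the half that ends as the saturated ketone; C1′ is the CH2 linker on C2′. Steps 9–16 build that half from 16; step 17 makes the C2–C3 aldehyde of the enone half from the same 16.

Remark: in 35 and 37 every stereocentre already present (C6, C9, C10, C2′, C5′, C6′, C9′, C10′) has the configuration of the target; 37 lacks only C4 and C5, which step 21 sets.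

Assumption: the C9 (C9′) methyl is axial on ring B and overhangs one face of C2 (C2′). The target C2′ epimer has C1′ on that same side and is taken to be the less stable one. It is therefore made by hydrogen delivery to the open face and never exposed to base or hot acid while C3′ is a free ketone.

Assumption: hydroxy ketone 13 and alcohol 34 are drawn open-chain although each equilibrates with a cyclic hemiketal. The allyl-bearing ring carbon of 7 and 9–15 and the carbinol carbon of 34 are epimer mixtures that later steps erase.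

Step 1
Reactants: 1 (R)-butane-1,3-diol
Product: 2 (R)-4-iodobutan-2-ol
Conditions: PPh3, I2, imidazole, CH2Cl2, 0 °C
Reagents that add atoms: iodine, II
Why: Appel-type iodination (Garegg–Samuelsson conditions) converts only the unhindered primary hydroxyl, so the secondary carbinol centre, the future C9, keeps its R configuration.

Step 2
Reactants: 2 (R)-4-iodobutan-2-ol
Product: 3 triethyl{[(2R)-4-iodobutan-2-yl]oxy}silane
Conditions: Et3SiCl, imidazole, DMF, 0 °C
Reagents that add atoms: chlorotriethylsilane, CC[Si](Cl)(CC)CC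
Why: Routine silyl ether formation masks the alcohol for the azaenolate alkylation and is later removed by dilute acid.

Step 3
Reactants: 4 4,4-dimethylcyclopent-2-en-1-one; 5 allyl bromide
Product: 7 4,4-dimethyl-2-(prop-2-en-1-yl)cyclopentan-1-one (racemic), via lithium enolate 6 (not isolated)
Conditions: Li, NH3(l)/THF, t-BuOH (1 equiv), −78 °C; then 5, −78 → −33 °C
Reagents that add atoms: none
Why: Stork reductive alkylation: dissolving-metal reduction of the enone gives the regiodefined enolate, which allyl bromide alkylates at the former α-carbon, the future C10.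

Step 4
Reactants: 7 4,4-dimethyl-2-(prop-2-en-1-yl)cyclopentan-1-one; 8 SAMP, (S)-1-amino-2-(methoxymethyl)pyrrolidine
Product: 9 SAMP hydrazone of 7
Conditions: TsOH (cat.), cyclohexane, reflux (Dean–Stark)
Reagents that add atoms: none
Why: Hydrazone condensation, in which the amino nitrogen settles anti to the allyl-bearing α-carbon and so points toward the CH2 that is to be alkylated.

Step 5
Reactants: 9 SAMP hydrazone of 7; 3 triethyl{[(2R)-4-iodobutan-2-yl]oxy}silane
Product: 11 C6-alkylated SAMP hydrazone, via lithium azaenolate 10 (not isolated)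
Conditions: LiN(i-Pr)2, THF, 0 °C; then 3, −100 °C → rt
Reagents that add atoms: none
Why: Enders SAMP-hydrazone alkylation: the amide removes a proton from the less substituted α-CH2 and the chelated azaenolate takes up the primary iodide on the face opposite the methoxymethyl arm, which should set C6 as R (the usual sense for SAMP with cyclic ketones).

Step 6
Reactants: 11 C6-alkylated SAMP hydrazone
Product: 13 (2R)-2-[(3R)-3-hydroxybutyl]-3,3-dimethyl-5-(prop-2-en-1-yl)cyclopentan-1-one, via silyl ether ketone 12 (not isolated)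
Conditions: sat. aq. (CO2H)2, Et2O, rt; then 1 M HCl, THF, rt
Reagents that add atoms: water, O
Why: Mild two-phase acid hydrolysis of the hydrazone, a method that spares α-stereocentres, followed by acid cleavage of the triethylsilyl ether.

Step 7
Reactants: 13 hydroxy ketone
Product: 14 secondary tosylate of 13
Conditions: TsCl, pyridine, DMAP (cat.), CH2Cl2, 0 °C → rt
Reagents that add atoms: 4-methylbenzenesulfonyl chloride, Cc1ccc(cc1)S(Cl)(=O)=O
Why: Sulfonylation at oxygen turns the secondary alcohol into a leaving group with retention at the carbinol carbon.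

Step 8
Reactants: 14 secondary tosylate
Product: 16 (1R,2S,5R)-2,6,6-trimethyl-1-(prop-2-en-1-yl)bicyclo[3.2.1]octan-8-one, via potassium enolate 15 (not isolated)
Conditions: KN(SiMe3)2 (1.1 equiv), THF, −78 °C → rt (14 added to the base)
Reagents that add atoms: none
Why: Intramolecular enolate C-alkylation (6-(enolendo)-exo-tet, the classical α,α′-annulation of cyclopentanones to bicyclo[3.2.1]octan-8-ones): the amide removes the less hindered C10–H and the enolate displaces the tosylate with inversion, so (R)-C9–OTs becomes (S)-C9 with its methyl axial on ring B, while the tether on C6 can only reach the cis face and thereby fixes C10.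

Step 9
Reactants: 16 allyl bicyclooctanone
Product: 17 (1S,2S,5R)-2,6,6-trimethyl-1-(2-oxopropyl)bicyclo[3.2.1]octan-8-one
Conditions: PdCl2 (10 mol %), CuCl, O2 (1 atm), DMF/H2O 7:1, rt
Reagents that add atoms: water, O
Why: Tsuji–Wacker oxidation of the terminal alkene gives the methyl ketone with Markovnikov regiochemistry, the standard entry to 1,4-diketones from α-allyl ketones.

Step 10
Reactants: 17 1,4-diketone
Product: 19 tricyclic C4′=C5′ enone, via aldol adduct 18 (not isolated)
Conditions: KOt-Bu, t-BuOH, 70 °C
Reagents that add atoms: none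
Why: Aldol cyclodehydration of a 1,4-diketone to a cyclopentenone: only the methyl (C4′) enolate can reach the non-enolisable bridge carbonyl C5′, and E1cB loss of water gives the enone, a rehearsal of the key step on the simple diketone.

Step 11
Reactants: 19 tricyclic enone
Product: 22 2′-methylene dienone, via Mannich base 20 (not isolated), via methiodide 21 (not isolated)
Conditions: LiN(i-Pr)2, THF, −78 °C; Me2N=CH2 I, −78 °C → rt; then MeI, CH2Cl2/MeOH, rt; then sat. aq. NaHCO3, CH2Cl2, rt
Reagents that add atoms: N,N-dimethylmethyleneiminium iodide, C=[N+](C)C.[I-]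
Why: Eschenmoser methylenation (Mannich reaction of the only possible enolate, at C2′, then Hofmann-type β-elimination of the quaternised amine) installs the exocyclic methylene whose carbon becomes the linker C1′.

Step 12
Reactants: 22 2′-methylene dienone
Product: 24 2′-allyl enone, via magnesium enolate 23 (not isolated)
Conditions: CH2=CHMgBr, CuBr·SMe2 (10 mol %), THF, −78 °C; then AcOH, THF, −78 °C
Reagents that add atoms: vinylmagnesium bromide, C=C[Mg]Br
Why: Copper-catalysed 1,4-addition of the vinyl Grignard reagent to the exocyclic s-cis enone (the tetrasubstituted ring enone is inert), then kinetic protonation of the C2′ enolate on the face opposite the axial C9′ methyl that overhangs the other face, which should place C1′ syn to that methyl as in the target.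

Step 13
Reactants: 24 2′-allyl enone
Product: 26 2′-allyl saturated ketone, via lithium enolate 25 (not isolated)
Conditions: Li, NH3(l)/THF, t-BuOH (1 equiv), −78 °C (24 added to the blue solution); then NH4Cl
Reagents that add atoms: none
Why: Birch-type dissolving-metal enone reduction: protonation of C5′ gives the only low-strain fusion (rings A and C cis, H5′ toward ring B), and the regiodefined C3′–C4′ enolate leaves C2′ and the isolated alkene untouched.

Step 14
Reactants: 26 2′-allyl saturated ketone
Product: 27 ethylene ketal of 26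
Conditions: Me3SiOCH2CH2OSiMe3, Me3SiOTf (5 mol %), CH2Cl2, −78 → −20 °C; pyridine
Reagents that add atoms: 1,2-bis(trimethylsilyloxy)ethane, C[Si](C)(C)OCCO[Si](C)(C)C
Why: Noyori ketalisation runs at low temperature without enolisation, so C2′ is locked unchanged next to a carbon that can no longer enolise.

Step 15
Reactants: 27 allyl ketal
Product: 29 ketal alcohol HO–C4H2–C1′H2–C2′, via ozonide 28 (not isolated)
Conditions: O3, CH2Cl2, −78 °C; then NaBH4, MeOH, −78 → 0 °C
Reagents that add atoms: ozone, [O-][O+]=O
Why: Ozonolysis with borohydride work-up cuts the terminal alkene to the primary alcohol and leaves the two-carbon arm C1′–C4.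

Step 16
Reactants: 29 ketal alcohol
Product: 30 ketal bromide Br–C4H2–C1′H2–C2′
Conditions: CBr4, PPh3, 2,6-lutidine, CH2Cl2, 0 °C
Reagents that add atoms: carbon tetrabromide, BrC(Br)(Br)Br
Why: Appel bromination of an unhindered primary alcohol under buffered conditions that keep the ketal intact.

Step 17
Reactants: 16 allyl bicyclooctanone
Product: 32 2-[(1S,2S,5R)-2,6,6-trimethyl-8-oxobicyclo[3.2.1]octan-1-yl]acetaldehyde, via ozonide 31 (not isolated)
Conditions: O3, CH2Cl2, −78 °C; then PPh3, −78 °C → rt
Reagents that add atoms: ozone, [O-][O+]=O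
Why: Ozonolysis with reductive work-up gives the C3 aldehyde, and the saturated bridge ketone is inert to ozone.

Step 18
Reactants: 30 ketal bromide; 32 keto aldehyde
Product: 34 coupled secondary alcohol (C3 epimers), via Grignard reagent 33 (not isolated)
Conditions: Mg, THF, 40 °C; then 32, THF, −78 °C; aq. NH4Cl
Reagents that add atoms: none
Why: Grignard addition forms the C3–C4 bond: at −78 °C the aldehyde should react far faster than the bridge ketone flanked by a quaternary carbon and a bridgehead, and the δ-ketal Grignard reagent cannot β-eliminate.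

Step 19
Reactants: 34 coupled secondary alcohol
Product: 35 aldol precursor, the C3/C5 1,4-diketone carrying the ketalised saturated half
Conditions: Dess–Martin periodinane, NaHCO3, CH2Cl2, rt
Reagents that add atoms: none
Why: Dess–Martin oxidation of the secondary alcohol under buffered, non-enolising conditions gives the 1,4-diketone without touching the ketal.

Step 20
Reactants: 35 aldol precursor
Product: 37 tricyclic C4=C5 enone linked through C1′ to the ketalised saturated half, via aldol adduct 36 (not isolated)
Conditions: KOt-Bu (1.5 equiv), t-BuOH/THF, 70 °C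
Reagents that add atoms: none
Why: KOt-Bu enolises the C3 ketone of 35 reversibly toward C2 and C4; only the C4 enolate can cyclise, adding to the strained C5 bridge carbonyl to give aldol 36, and E1cB loss of water through the C3–C4 enolate then delivers the tetrasubstituted C4=C5 enone 37. The closest known reaction is the base-mediated cyclodehydration of 1,4-diketones to fused cyclopentenones, rehearsed on diketone 17 in step 10. Ring A (C2–C3–C4–C5–C10) closes by 5-exo-trig attack on the C5 carbonyl, enolendo with respect to the C3=C4 enolate, the mode common to all such 1,4-diketone aldolisations and the reason the step is run warm. No stereocentre is created, since C4 and C5 both end sp2 and are set in step 21, and no existing one is at risk: C6, C9 and C10 cannot enolise and C2′ sits next to the ketal carbon. The step needs site selectivity between enolates and between carbonyls, and the substrate secures both: the C2 enolate could only form a three-membered ring, C5 is the sole carbonyl within five-ring reach of C4, C5 has no α-hydrogen it can lose (C10 is quaternary, C6 a bridgehead), and C3′ is masked as its dioxolane. Because the new double bond is exocyclic to the bicyclo[3.2.1]octane at its one-carbon bridge it adds no bridgehead-alkene strain, so dehydration should be irreversible and pull the aldol equilibrium to 37.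

Step 21
Reactants: 37 tricyclic C4=C5 enone
Product: 40 saturated diketone monoketal with C4 and C5 as in the target, via lithium enolate 38 (not isolated), via ketone epimers 39 (not isolated)
Conditions: Li, NH3(l)/THF, t-BuOH (1 equiv), −78 °C; NH4Cl; then NaOMe, MeOH, rt
Reagents that add atoms: none
Why: Birch-type enone reduction protonates C5 so that rings A and C become cis-fused (a trans-bicyclo[3.3.0]octane would be far more strained), and methoxide then equilibrates the enolisable C4 to the epimer with C1′ on the convex face, away from the C12 methyl, which is the target configuration.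

Step 22
Reactants: 40 saturated diketone monoketal
Product: 42 C2-(dimethylaminomethyl) diketone, via Mannich base ketal 41 (not isolated)
Conditions: LiN(i-Pr)2, THF, −78 °C; Me2N=CH2 I, −78 °C → rt; then 1 M HCl, THF, 0 °C → rt; NaHCO3 work-up
Reagents that add atoms: N,N-dimethylmethyleneiminium iodide, C=[N+](C)C.[I-]; water, O
Why: Kinetic deprotonation should occur at the C2 methylene and not at the substituted C4 methine, the enolate adds to the iminium salt (Mannich reaction), and brief cold aqueous acid then removes the dioxolane while the amine is held as its ammonium salt.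

Step 23
Reactants: 42 C2-(dimethylaminomethyl) diketone
Product: 44 target, via methiodide 43 (not isolated)
Conditions: MeI, CH2Cl2/MeOH, rt; then sat. aq. NaHCO3, CH2Cl2, rt
Reagents that add atoms: none
Why: Quaternisation and Hofmann-type β-elimination under bicarbonate (the second half of the Eschenmoser methylenation) unveil the exocyclic enone under conditions too mild to epimerise C2′ or C4.

Compound list

1 | (R)-butane-1,3-diol | C[C@@H](O)CCO | starting material
2 | (R)-4-iodobutan-2-ol | C[C@@H](O)CCI | intermediate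
3 | triethyl{[(2R)-4-iodobutan-2-yl]oxy}silane | C[C@@H](O[Si](CC)(CC)CC)CCI | intermediate
4 | 4,4-dimethylcyclopent-2-en-1-one | O=C1C=CC(C)(C)C1 | starting material
5 | allyl bromide (3-bromoprop-1-ene) | C=CCBr | starting material
6 | lithium 4,4-dimethylcyclopent-1-en-1-olate | [Li+].[O-]C1=CCC(C)(C)C1 | intermediate
7 | 4,4-dimethyl-2-(prop-2-en-1-yl)cyclopentan-1-one (racemic) | C=CCC1CC(C)(C)CC1=O | intermediate
8 | SAMP, (S)-1-amino-2-(methoxymethyl)pyrrolidine | COC[C@@H]1CCCN1N | starting material
9 | SAMP hydrazone of 7 (amino N syn to the ring CH2 next to CMe2; allyl carbon epimers) | COC[C@@H]1CCCN1/N=C2\CC(C)(C)CC2CC=C | intermediate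
10 | lithium azaenolate of 9 (C=C toward the CH2 next to CMe2) | [Li+].COC[C@@H]1CCCN1[N-]C2=CC(C)(C)CC2CC=C | intermediate
11 | SAMP hydrazone of (2R)-3,3-dimethyl-5-(prop-2-en-1-yl)-2-[(3R)-3-(triethylsilyloxy)butyl]cyclopentan-1-one | COC[C@@H]1CCCN1/N=C2\[C@H](CC[C@@H](C)O[Si](CC)(CC)CC)C(C)(C)CC2CC=C | intermediate
12 | (2R)-3,3-dimethyl-5-(prop-2-en-1-yl)-2-[(3R)-3-(triethylsilyloxy)butyl]cyclopentan-1-one (C5 epimers) | O=C1C(CC=C)CC(C)(C)[C@H]1CC[C@@H](C)O[Si](CC)(CC)CC | intermediate
13 | (2R)-2-[(3R)-3-hydroxybutyl]-3,3-dimethyl-5-(prop-2-en-1-yl)cyclopentan-1-one (C5 epimers) | O=C1C(CC=C)CC(C)(C)[C@H]1CC[C@@H](C)O | intermediate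
14 | (2R)-4-[(1R)-2,2-dimethyl-5-oxo-4-(prop-2-en-1-yl)cyclopentyl]butan-2-yl 4-methylbenzenesulfonate (allyl carbon epimers) | O=C1C(CC=C)CC(C)(C)[C@H]1CC[C@@H](C)OS(=O)(=O)c1ccc(C)cc1 | intermediate
15 | potassium enolate of 14 (C=C toward the allyl-bearing carbon) | [K+].[O-]C1=C(CC=C)CC(C)(C)[C@H]1CC[C@@H](C)OS(=O)(=O)c1ccc(C)cc1 | intermediate
16 | (1R,2S,5R)-2,6,6-trimethyl-1-(prop-2-en-1-yl)bicyclo[3.2.1]octan-8-one | C=CC[C@]12C(=O)[C@H](CC[C@@H]1C)C(C)(C)C2 | intermediate
17 | (1S,2S,5R)-2,6,6-trimethyl-1-(2-oxopropyl)bicyclo[3.2.1]octan-8-one | CC(=O)C[C@]12C(=O)[C@H](CC[C@@H]1C)C(C)(C)C2 | intermediate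
18 | aldol adduct of 17 (tertiary OH on bridge carbon C5′, rings A and C cis-fused) | O=C1C[C@]23[C@@H](C)CC[C@@H]([C@]3(O)C1)C(C)(C)C2 | intermediate
19 | tricyclic enone: ring A cyclopentenone with C4′=C5′ at the one-carbon bridge, C2′ unsubstituted | O=C1C[C@]23[C@@H](C)CC[C@@H](C3=C1)C(C)(C)C2 | intermediate
20 | 2′-(dimethylaminomethyl) derivative of 19 (CH2N on the C11′ side) | CN(C)C[C@H]1C(=O)C=C2[C@@H]3CC[C@H](C)[C@]12CC3(C)C | intermediate
21 | methiodide of 20 | C[N+](C)(C)C[C@H]1C(=O)C=C2[C@@H]3CC[C@H](C)[C@]12CC3(C)C.[I-] | intermediate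
22 | 2′-methylene dienone (exocyclic C2′=C1′, ring C4′=C5′) | C=C1C(=O)C=C2[C@@H]3CC[C@H](C)[C@]12CC3(C)C | intermediate
23 | bromomagnesium C2′=C3′ enolate from vinyl addition to 22 | C=CCC1=C(O[Mg]Br)C=C2[C@@H]3CC[C@H](C)[C@]12CC3(C)C | intermediate
24 | 2′-allyl enone (C1′ on the side of the C9′ methyl, H2′ on the C11′ side) | C=CC[C@@H]1C(=O)C=C2[C@@H]3CC[C@H](C)[C@]12CC3(C)C | intermediate
25 | lithium C3′–C4′ enolate from reduction of 24 | [Li+].C=CC[C@@H]1C([O-])=C[C@H]2[C@@H]3CC[C@H](C)[C@]12CC3(C)C | intermediate
26 | 2′-allyl saturated ketone (H5′ on the ring B side, rings A and C cis-fused) | C=CC[C@@H]1C(=O)C[C@H]2[C@@H]3CC[C@H](C)[C@]12CC3(C)C | intermediate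
27 | ethylene ketal (C3′ dioxolane) of 26 | C=CC[C@@H]1C4(OCCO4)C[C@H]2[C@@H]3CC[C@H](C)[C@]12CC3(C)C | intermediate
28 | ozonide (1,2,4-trioxolane) of 27 | C1(C[C@@H]2C5(OCCO5)C[C@H]3[C@@H]4CC[C@H](C)[C@]23CC4(C)C)OCOO1 | intermediate
29 | ketal alcohol, HO–C4H2–C1′H2 on C2′ of the ketalised tricycle | OCC[C@@H]1C4(OCCO4)C[C@H]2[C@@H]3CC[C@H](C)[C@]12CC3(C)C | intermediate
30 | ketal bromide, Br–C4H2–C1′H2 on C2′ of the ketalised tricycle | BrCC[C@@H]1C4(OCCO4)C[C@H]2[C@@H]3CC[C@H](C)[C@]12CC3(C)C | intermediate
31 | ozonide (1,2,4-trioxolane) of 16 | C1(C[C@]23C(=O)[C@H](CC[C@@H]2C)C(C)(C)C3)OCOO1 | intermediate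
32 | 2-[(1S,2S,5R)-2,6,6-trimethyl-8-oxobicyclo[3.2.1]octan-1-yl]acetaldehyde | O=CC[C@]12C(=O)[C@H](CC[C@@H]1C)C(C)(C)C2 | intermediate
33 | Grignard reagent from 30 | Br[Mg]CC[C@@H]1C4(OCCO4)C[C@H]2[C@@H]3CC[C@H](C)[C@]12CC3(C)C | intermediate
34 | coupled alcohol (C3 carbinol epimers): bicyclooctanone–C2H2–C3H(OH)–C4H2–C1′H2–C2′ of the ketalised tricycle | OC(CC[C@@H]2C4(OCCO4)C[C@H]3[C@@H]4CC[C@H](C)[C@]23CC4(C)C)C[C@]12C(=O)[C@H](CC[C@@H]1C)C(C)(C)C2 | intermediate
35 | aldol precursor: bicyclo[3.2.1]octan-8-one with the C3 ketone chain on C10 carrying the ketalised saturated half | O=C(CC[C@@H]2C4(OCCO4)C[C@H]3[C@@H]4CC[C@H](C)[C@]23CC4(C)C)C[C@]12C(=O)[C@H](CC[C@@H]1C)C(C)(C)C2 | intermediate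
36 | aldol adduct of 35 (tertiary OH on C5, rings A and C cis-fused, C1′ on the convex face) | O=C1C[C@]23[C@@H](C)CC[C@@H]([C@]3(O)[C@H]1C[C@@H]1C4(OCCO4)C[C@H]5[C@@H]4CC[C@H](C)[C@]15CC4(C)C)C(C)(C)C2 | intermediate
37 | aldol product: tricyclic C4=C5 enone linked through C1′ to the ketalised saturated half | O=C1C[C@]23[C@@H](C)CC[C@@H](C3=C1C[C@@H]1C4(OCCO4)C[C@H]5[C@@H]4CC[C@H](C)[C@]15CC4(C)C)C(C)(C)C2 | intermediate
38 | lithium C3–C4 enolate from reduction of 37 | C1C([O-])=C(C[C@@H]4C7(OCCO7)C[C@H]5[C@@H]6CC[C@H](C)[C@]45CC6(C)C)[C@H]2[C@@H]3CC[C@H](C)[C@]12CC3(C)C.[Li+] | intermediate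
39 | saturated ketone as C4 epimers (C5–H set) | C1C(=O)C(C[C@@H]4C7(OCCO7)C[C@H]5[C@@H]6CC[C@H](C)[C@]45CC6(C)C)[C@H]2[C@@H]3CC[C@H](C)[C@]12CC3(C)C | intermediate
40 | saturated diketone monoketal, C4 and C5 as in the target, C2 still CH2 | C1C(=O)[C@H](C[C@@H]4C7(OCCO7)C[C@H]5[C@@H]6CC[C@H](C)[C@]45CC6(C)C)[C@H]2[C@@H]3CC[C@H](C)[C@]12CC3(C)C | intermediate
41 | C2-(dimethylaminomethyl) derivative of 40 (ketal; CH2N on the C11 side) | CN(C)C[C@H]1C(=O)[C@H](C[C@@H]4C7(OCCO7)C[C@H]5[C@@H]6CC[C@H](C)[C@]45CC6(C)C)[C@H]2[C@@H]3CC[C@H](C)[C@]12CC3(C)C | intermediate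
42 | C2-(dimethylaminomethyl) diketone (C3′ ketone free) | CN(C)C[C@H]1C(=O)[C@H](C[C@@H]4C(=O)C[C@H]5[C@@H]6CC[C@H](C)[C@]45CC6(C)C)[C@H]2[C@@H]3CC[C@H](C)[C@]12CC3(C)C | intermediate
43 | methiodide of 42 | C[N+](C)(C)C[C@H]1C(=O)[C@H](C[C@@H]4C(=O)C[C@H]5[C@@H]6CC[C@H](C)[C@]45CC6(C)C)[C@H]2[C@@H]3CC[C@H](C)[C@]12CC3(C)C.[I-] | intermediate
44 | target | C=C1C(=O)[C@H](C[C@@H]2C(=O)C[C@H]3[C@@H]4CC[C@H](C)[C@]23CC4(C)C)[C@H]2[C@@H]3CC[C@H](C)[C@]12CC3(C)C | target

Total step count: 23. Longest linear sequence: 20 steps (from 4, or equally from 1, through 16, 30 and 35 to 44).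

Steps most likely to fail

Step 20. What may go wrong: ring closure at the hindered bridge carbonyl may be slow, the aldol equilibrium may rest at the open diketone or at aldol 36, and dehydration to a tetrasubstituted alkene may stall while prolonged base erodes material. Fallback (intramolecular Horner–Wadsworth–Emmons olefination in place of aldol dehydration): it sets out from bromide 30 and aldehyde 32. Arbuzov reaction of 30 with P(OMe)3 (neat, 110 °C) should give the dimethyl phosphonate F1. Its α-lithio derivative (n-BuLi, THF, −78 °C) adds to 32 to give the β-hydroxy phosphonate F2. Dess–Martin oxidation gives the β-keto phosphonate F3, which is 35 with P(O)(OMe)2 on C4. NaH in THF then closes ring A by olefination of the C5 ketone; loss of dimethyl phosphate makes the closure irreversible. The route is rejoined at 37.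

Step 12. What may go wrong: poor facial selectivity in the protonation of the C2′ enolate, or epimerisation of the less stable C2′ epimer during work-up and the steps before the ketal is in place. Fallback (C2′ set by hydroboration on a ketal, with no enolisable carbonyl present): it sets out from enone 19, whose Mannich base 20 is isolated instead of being eliminated. Li/NH3 as in step 13 should give the saturated amino ketone F4. Ethylene glycol with TsOH (1.2 equiv, benzene, Dean–Stark) gives the amino ketal F5, whose C2′ configuration is immaterial. MeI gives the methiodide F6, and KOt-Bu (THF, 60 °C) eliminates trimethylamine to the α-methylene ketal F7. 9-BBN should add to the exocyclic alkene from the face away from the C9′ methyl and give the alkylborane F8 with the hydrogen on C2′ where the target needs it. B-alkyl Suzuki–Miyaura coupling of F8 with vinyl bromide (Pd(dppf)Cl2, K3PO4, THF/DMF/H2O) rejoins the route at ketal 27.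

Step 8. What may go wrong: competing elimination of the secondary tosylate, enolisation toward C6 (which would break the stereochemical link between C6 and C9), or slow closure at a fully substituted enolate carbon. Fallback (ring B closed by a metalated hydrazone in place of a potassium enolate): it sets out from hydrazone 11. Bu4NF removes the silyl group to give the hydroxy hydrazone F9, and TsCl in pyridine gives the tosylate hydrazone F10. LiN(i-Pr)2 (THF, 0 °C) metalates the allyl-bearing α-carbon; the azaenolate is more nucleophilic and less prone to elimination or oxygen alkylation, and should close ring B with the same inversion at C9 to give the bicyclic hydrazone F11. Hydrolysis with aqueous oxalic acid rejoins the route at 16.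

Further compounds

F1 | step 20 | dimethyl phosphonate from 30, (MeO)2P(O)–C4H2–C1′H2 on C2′ of the ketalised tricycle | COP(=O)(OC)CC[C@@H]1C4(OCCO4)C[C@H]2[C@@H]3CC[C@H](C)[C@]12CC3(C)C
F2 | step 20 | β-hydroxy phosphonate (C3 carbinol, phosphonate on C4; epimers) | OC(C[C@]12C(=O)[C@H](CC[C@@H]1C)C(C)(C)C2)C(C[C@@H]2C4(OCCO4)C[C@H]3[C@@H]4CC[C@H](C)[C@]23CC4(C)C)P(=O)(OC)OC
F3 | step 20 | β-keto phosphonate (35 with P(O)(OMe)2 on C4) | O=C(C[C@]12C(=O)[C@H](CC[C@@H]1C)C(C)(C)C2)C(C[C@@H]2C4(OCCO4)C[C@H]3[C@@H]4CC[C@H](C)[C@]23CC4(C)C)P(=O)(OC)OC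
F4 | step 12 | saturated 2′-(dimethylaminomethyl) ketone | CN(C)C[C@H]1C(=O)C[C@H]2[C@@H]3CC[C@H](C)[C@]12CC3(C)C
F5 | step 12 | ethylene ketal of F4 (C2′ epimers) | CN(C)CC1C4(OCCO4)C[C@H]2[C@@H]3CC[C@H](C)[C@]12CC3(C)C
F6 | step 12 | methiodide of F5 | C[N+](C)(C)CC1C4(OCCO4)C[C@H]2[C@@H]3CC[C@H](C)[C@]12CC3(C)C.[I-]
F7 | step 12 | α-methylene ketal (exocyclic C2′=C1′ next to the dioxolane) | C=C1C4(OCCO4)C[C@H]2[C@@H]3CC[C@H](C)[C@]12CC3(C)C
F8 | step 12 | B-alkyl-9-borabicyclo[3.3.1]nonane, boron on C1′, H2′ on the C11′ side | C(B5C6CCCC5CCC6)[C@@H]1C4(OCCO4)C[C@H]2[C@@H]3CC[C@H](C)[C@]12CC3(C)C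
F9 | step 8 | hydroxy hydrazone (11 without the silyl group) | COC[C@@H]1CCCN1/N=C2\[C@H](CC[C@@H](C)O)C(C)(C)CC2CC=C
F10 | step 8 | tosylate hydrazone | COC[C@@H]1CCCN1/N=C2\[C@H](CC[C@@H](C)OS(=O)(=O)c3ccc(C)cc3)C(C)(C)CC2CC=C
F11 | step 8 | SAMP hydrazone of 16 | C=CC[C@]12C(=NN3CCC[C@H]3COC)[C@H](CC[C@@H]1C)C(C)(C)C2
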